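**Plan**

- Retrosynthetic cuts, in order: the enone Cα=Cβ bond (aldol condensation with 4-hydroxybenzaldehyde); the C8–acetyl bond (Stille coupling of a C8 bromide); the C4 carbinol C–H (back to a C4 ketone with an epimerisable C3); the C3–C2 ring bond (back to an aryl glyoxal with an ortho O-isopropyl group); then Riley oxidation, O-alkylation and bromination back to 2'-hydroxy-6'-methoxyacetophenone.
- Forward: the benzene substituents are set first (Br at future C8, OCH(CH3)2 as future O1/C2, acetyl oxidised to C(=O)CH=O as future C4/C3). The pyranone ring then closes photochemically, followed by reduction, acetyl installation and chalcone formation; the route is linear.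
- Enabling feature: in glyoxal 5 the aldehyde oxygen of the ArC(=O)–CH=O unit is 1,7-related to the methine hydrogen of the ortho OCH(CH3)2 group. Visible-light excitation of the 1,2-dicarbonyl chromophore therefore leads, by hydrogen transfer and biradical coupling, to the C3–C2 bond of the dihydropyran ring (O1–C2–C3–C4–C4a–C8a), turning an isopropyl ether C–H into the quaternary C2.
- Stereochemistry: C3 is formed racemic but is α to the C4 ketone. A dynamic kinetic resolution by asymmetric transfer hydrogenation with an (R,R)-TsDPEN–Ru catalyst sets C4 under catalyst control and C3 by hydride delivery anti to the C3–OH, giving the cis-(3S,4S)-diol. No later step touches either centre.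

Key step: step 4

Remark: chroman numbering (O1, C2, C3, C4, C4a, C5–C8, C8a) is used for these atoms also in open-chain precursors; reagents that add atoms are named on their own line and carry no number.

**Step 1**
Reactants: 1 1-(2-hydroxy-6-methoxyphenyl)ethanone
Product: 2 1-(3-bromo-2-hydroxy-6-methoxyphenyl)ethanone
Conditions: NBS (1.0 equiv), i-Pr2NH (10 mol %), CH2Cl2, 0 °C
Reagents that add atoms: N-bromosuccinimide, O=C1CCC(=O)N1Br
Why: Amine-mediated ortho-bromination of a phenol (electrophilic aromatic substitution); C3' is ortho to the hydroxyl and para to the methoxy group so both donors converge on it, while C5' is screened by the methoxy methyl group, which is turned away from the acetyl group.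

**Step 2**
Reactants: 2 1-(3-bromo-2-hydroxy-6-methoxyphenyl)ethanone
Product: 3 1-(3-bromo-6-methoxy-2-isopropoxyphenyl)ethanone
Conditions: 2-bromopropane (4 equiv), Cs2CO3, DMF, 60 °C
Reagents that add atoms: 2-bromopropane, CC(C)Br
Why: Williamson ether synthesis; the hindered, chelated phenoxide should be alkylated in a polar aprotic solvent with caesium as counter-ion and an excess of the secondary bromide to offset E2 loss.

**Step 3**
Reactants: 3 1-(3-bromo-6-methoxy-2-isopropoxyphenyl)ethanone
Product: 5 2-(3-bromo-6-methoxy-2-isopropoxyphenyl)-2-oxoacetaldehyde, via glyoxal hydrate 4 (not isolated)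
Conditions: SeO2 (1.5 equiv), 1,4-dioxane/H2O (20:1), 100 °C; then PhMe, Dean–Stark
Reagents that add atoms: selenium dioxide, O=[Se]=O; water, O (held only in hydrate 4)
Why: Riley oxidation of an aryl methyl ketone to the arylglyoxal, which has no second enolisable position and should tolerate the aryl bromide and both ethers; azeotropic removal of water frees the yellow 1,2-dicarbonyl chromophore needed in step 4.

**Step 4**
Reactants: 5 2-(3-bromo-6-methoxy-2-isopropoxyphenyl)-2-oxoacetaldehyde
Product: 7 rac-8-bromo-3-hydroxy-5-methoxy-2,2-dimethylchroman-4-one, via triplet 1,6-biradical 6 (not isolated)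
Conditions: hν (440 nm LED), degassed PhH (0.01 M), Ar, 20 °C
Reagents that add atoms: none
Why: Blue light excites the n→π* band of the aryl 1,2-dicarbonyl unit; after intersystem crossing the aldehyde oxygen of the triplet abstracts the methine hydrogen of the ortho OCH(CH3)2 group through an eight-membered transition state (1,7-hydrogen transfer) to give biradical 6 (an α-aryloxy tertiary radical and a hydroxy-substituted α-keto radical), which after spin inversion couples to form the C3–C2 bond. The closest known reaction type is the Norrish–Yang photocyclisation of 1-(2-alkoxyphenyl)alkane-1,2-diones to 3-hydroxychroman-4-ones, itself an extension of the cyclisation of 1,2-diketones through their remote carbonyl group. The only ring closed is the six-membered dihydropyranone ring O1–C2–C3–C4–C4a–C8a, and it closes by recombination of a 1,6-biradical, not by an ionic exo or endo attack. C3 is the only new stereocentre and is deliberately left racemic, because it is α to the C4 ketone and is equilibrated and fixed in step 5; C2 carries two identical methyl groups. The step needs site selectivity for the tertiary O–CH over the primary C–H bonds of the methoxy group on the other ortho carbon, which the weaker tertiary α-oxy C–H bond should secure, and for abstraction by the distal aldehyde oxygen over the ketone oxygen (which would lead to a benzofuran-3-ol), which follows the usual preference of triplet 1,2-diones and is helped by the two ortho substituents that twist the ketone out of the arene plane. The aryl bromide, the arene and product 7 do not absorb at this wavelength, and high dilution with exclusion of oxygen should suppress intermolecular abstraction of the aldehyde hydrogen and peroxide formation.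

**Step 5**
Reactants: 7 rac-8-bromo-3-hydroxy-5-methoxy-2,2-dimethylchroman-4-one
Product: 9 (3S,4S)-8-bromo-5-methoxy-2,2-dimethylchromane-3,4-diol, via enediol 8 (not isolated)
Conditions: RuCl[(R,R)-TsDPEN](p-cymene) (2 mol %), HCO2H/Et3N (1:1), DMF, 40 °C
Reagents that add atoms: none
Why: Noyori-type asymmetric transfer hydrogenation run as a dynamic kinetic resolution: the amine interconverts the enantiomers of 7 through enediol 8, and the (R,R)-catalyst should reduce only (3R)-7, delivering hydride to C4 anti to the C3 hydroxyl with the facial sense that turns chroman-4-one into (R)-chroman-4-ol; here that is the (4S) carbinol cis to the C3–OH, i.e. (3S,4S) (the C3 descriptor changes from R to S only because C2 now outranks C4).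

**Step 6**
Reactants: 9 (3S,4S)-8-bromo-5-methoxy-2,2-dimethylchromane-3,4-diol
Product: 11 1-[(3S,4S)-3,4-dihydroxy-5-methoxy-2,2-dimethylchroman-8-yl]ethanone, via 1-ethoxyvinyl arene 10 (not isolated)
Conditions: tributyl(1-ethoxyvinyl)stannane, PdCl2(PPh3)2 (5 mol %), PhMe, 100 °C; then 0.5 M HCl, THF, 0 °C
Reagents that add atoms: tributyl(1-ethoxyvinyl)stannane, CCCC[Sn](CCCC)(CCCC)C(=C)OCC; water, O
Why: Stille coupling with an acetyl-anion equivalent tolerates the free diol, and the enol ether should hydrolyse in cold dilute acid within minutes, before the benzylic C4–OH can ionise; the acetyl group is introduced only after step 5 so that no second aryl ketone is present during the reduction.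

**Step 7**
Reactants: 11 1-[(3S,4S)-3,4-dihydroxy-5-methoxy-2,2-dimethylchroman-8-yl]ethanone; 12 4-hydroxybenzaldehyde
Product: 14 (E)-1-[(3S,4S)-3,4-dihydroxy-5-methoxy-2,2-dimethylchroman-8-yl]-3-(4-hydroxyphenyl)prop-2-en-1-one (target), via aldol adduct 13 (not isolated)
Conditions: KOH (50 % aq., excess), EtOH, Ar, rt to 40 °C; then AcOH to pH 5–6
Reagents that add atoms: none
Why: Claisen–Schmidt condensation (aldol addition, then E1cB loss of water) should give the thermodynamically preferred (E)-enone; the two carbinol centres are not enolisable and are stable to base, and the ketone has no free ortho hydroxyl, so no flavanone can form.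

**Compound list**

1 | 1-(2-hydroxy-6-methoxyphenyl)ethanone | CC(=O)c1c(O)cccc1OC | starting material
2 | 1-(3-bromo-2-hydroxy-6-methoxyphenyl)ethanone | CC(=O)c1c(O)c(Br)ccc1OC | intermediate
3 | 1-(3-bromo-6-methoxy-2-isopropoxyphenyl)ethanone | CC(=O)c1c(OC(C)C)c(Br)ccc1OC | intermediate
4 | 1-(3-bromo-6-methoxy-2-isopropoxyphenyl)-2,2-dihydroxyethanone (glyoxal hydrate) | COc1ccc(Br)c(OC(C)C)c1C(=O)C(O)O | intermediate
5 | 2-(3-bromo-6-methoxy-2-isopropoxyphenyl)-2-oxoacetaldehyde | COc1ccc(Br)c(OC(C)C)c1C(=O)C=O | intermediate
6 | triplet 1,6-biradical (tertiary α-aryloxy radical and hydroxy α-keto radical) | COc1ccc(Br)c(O[C](C)C)c1C(=O)[CH]O | intermediate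
7 | rac-8-bromo-3-hydroxy-5-methoxy-2,2-dimethylchroman-4-one | COc1ccc(Br)c2c1C(=O)C(O)C(C)(C)O2 | intermediate
8 | 8-bromo-5-methoxy-2,2-dimethyl-2H-chromene-3,4-diol (enediol) | COc1ccc(Br)c2c1C(O)=C(O)C(C)(C)O2 | intermediate
9 | (3S,4S)-8-bromo-5-methoxy-2,2-dimethylchromane-3,4-diol (cis) | COc1ccc(Br)c2c1[C@H](O)[C@H](O)C(C)(C)O2 | intermediate
10 | (3S,4S)-8-(1-ethoxyvinyl)-5-methoxy-2,2-dimethylchromane-3,4-diol | COc1ccc(C(=C)OCC)c2c1[C@H](O)[C@H](O)C(C)(C)O2 | intermediate
11 | 1-[(3S,4S)-3,4-dihydroxy-5-methoxy-2,2-dimethylchroman-8-yl]ethanone | COc1ccc(C(C)=O)c2c1[C@H](O)[C@H](O)C(C)(C)O2 | intermediate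
12 | 4-hydroxybenzaldehyde | O=Cc1ccc(O)cc1 | starting material
13 | 1-[(3S,4S)-3,4-dihydroxy-5-methoxy-2,2-dimethylchroman-8-yl]-3-hydroxy-3-(4-hydroxyphenyl)propan-1-one (both epimers at the new carbinol) | COc1ccc(C(=O)CC(O)c2ccc(O)cc2)c2c1[C@H](O)[C@H](O)C(C)(C)O2 | intermediate
14 | (E)-1-[(3S,4S)-3,4-dihydroxy-5-methoxy-2,2-dimethylchroman-8-yl]-3-(4-hydroxyphenyl)prop-2-en-1-one | COc1ccc(C(=O)/C=C/c2ccc(O)cc2)c2c1[C@H](O)[C@H](O)C(C)(C)O2 | target

Total step count: 7. Longest linear sequence: 7 steps (1 to 14).

**Steps most likely to fail**

Step 4. The triplet may abstract hydrogen at the wrong site (from the methoxy group, or through the ketone oxygen to give a five-membered ring). Biradical 6 may also disproportionate or return the hydrogen instead of coupling, and the aldehyde may react intermolecularly. The fallback builds the same ring by ionic chemistry. It sets out from 2, which should condense with acetone under pyrrolidine catalysis (Kabbe condensation, PhMe, reflux) to 8-bromo-5-methoxy-2,2-dimethylchroman-4-one F1. The lithium enolate of F1 (LiHMDS, THF, −78 °C) should then be hydroxylated at C3 with 2-(phenylsulfonyl)-3-phenyloxaziridine to give 7, where the route is rejoined; steps 2 to 4 are then not needed.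

Step 5. Epimerisation at C3 may be slower than reduction, so that the process becomes a plain kinetic resolution with loss of diastereo- and enantiopurity. The hindered, electron-rich C4 ketone (peri-methoxy group) may be reduced sluggishly, and the enediol may drift to the isomeric 4-hydroxy-3-ketone. The fallback gives up asymmetric catalysis for substrate control plus resolution. It sets out from 7, which should be reduced by K-Selectride (THF, −78 °C) from the face anti to the C3 hydroxyl to the racemic cis-diol, a 1:1 mixture of 9 and (3R,4R)-8-bromo-5-methoxy-2,2-dimethylchromane-3,4-diol F2. Preparative chromatography on a chiral stationary phase should then deliver 9, where the route is rejoined.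

Step 7. The condensation may stall because the aldehyde is present as its electron-rich phenoxide, and long exposure to concentrated base may cause retro-aldol and Cannizzaro losses. The fallback carries the phenol masked, so that the electrophile is a neutral aldehyde, and releases it under neutral conditions. It sets out from 11, which should condense with commercial 4-(allyloxy)benzaldehyde (KOH, EtOH, rt) to (E)-3-[4-(allyloxy)phenyl]-1-[(3S,4S)-3,4-dihydroxy-5-methoxy-2,2-dimethylchroman-8-yl]prop-2-en-1-one F3. Palladium-catalysed allyl transfer (Pd(PPh3)4 cat., K2CO3, MeOH, rt) should then free the phenol and give 14.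

**Further compounds**

F1 | step 4 | 8-bromo-5-methoxy-2,2-dimethylchroman-4-one | COc1ccc(Br)c2c1C(=O)CC(C)(C)O2
F2 | step 5 | (3R,4R)-8-bromo-5-methoxy-2,2-dimethylchromane-3,4-diol | COc1ccc(Br)c2c1[C@@H](O)[C@@H](O)C(C)(C)O2
F3 | step 7 | (E)-3-[4-(allyloxy)phenyl]-1-[(3S,4S)-3,4-dihydroxy-5-methoxy-2,2-dimethylchroman-8-yl]prop-2-en-1-one | COc1ccc(C(=O)/C=C/c2ccc(OCC=C)cc2)c2c1[C@H](O)[C@H](O)C(C)(C)O2
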